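## The problem

Target 21 is (2R,3R,4R)-2-(4-hydroxy-3-methoxyphenyl)-4-(4-hydroxy-3,5-dimethoxybenzyl)-3-methyloxolane, numbered here O1, C2 (guaiacyl), C3 (methyl), C4 (syringylmethyl, benzylic carbon C7') and C5 (CH2). A single C–O bond closes the only ring, so the real task is the branched chain C2–C3–C4(C5)–C7': three contiguous stereocentres (aryl trans to methyl, methyl trans to arylmethyl) and two different aryl groups that must end up at C2 and C7' without ambiguity. The centres could relay to one another, because the all-trans ring is the relaxed one, but relay needs a first centre from elsewhere and ties absolute to relative control. C2 is the delicate atom: an electron-rich benzylic ether carbon that ionises under acid or Lewis acid, is attacked by benzylic oxidants and can be hydrogenolysed, so it is a poor controller and must be kept away from rough reagents. The two phenols have to stay masked through every organometallic step and be released last, next to the benzylic C2–O1 bond. The enabling feature is that C2, C3 and C4 are three CH units in a row, each carrying exactly one further branch (O, CH3, CH2), which is the pattern left when one carbon at a time is inserted into a C–B bond and the remaining chloride is displaced by a nucleophile. The two CH2 branches on C4 can be told apart because C5 can arrive as a nucleophile and C7' as the next inserted carbon, so a single chiral diol on boron can set all three centres.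

## Retrosynthesis

**21 ⇒ 20.** The two phenolic O–benzyl bonds are cut. Benzyl ethers survive every carbanion, boron and palladium step and leave in one neutral operation; the forward reaction must spare the benzylic C2–O1 bond of oxolane 20.

**20 ⇒ 18 (through tosylate 19).** O1–C5 is cut. The neighbouring cut, O1–C2, would close the ring through a benzylic cation and hand C2 to thermodynamics; it is kept in reserve. Closing at C5 breaks no bond to a stereocentre, so 1,4-diol 18 only has to be sulfonylated at its primary hydroxyl in preference to the hindered benzylic one.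

**18 ⇒ 17 ⇒ 15.** Two functional-group changes. The C2 hydroxyl comes from allyl ether 17. An allyl ether can be taken off under neutral metal catalysis, whereas a 4-methoxybenzyl ether would need a quinone oxidant or acid, both of which attack the guaiacyl carbinol position. The C5 hydroxyl comes from the C5–Si bond of silane 15. C5 must stay masked as silicon until boron is gone, because peroxide would oxidise a C–B bond first. Benzyldimethylsilyl is chosen over an alkoxysilane (which would hydrolyse during the coupling) and over a phenylsilane (which needs electrophilic unmasking that the arenes would not tolerate).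

**15 ⇒ 12 + 14.** The C7'–aryl bond is cut (sp3–sp2 cross-coupling). Cutting C4–C7' instead would make the syringylmethyl group the nucleophile at C4 and would reverse the sense of induction required from the diol. Cutting at the arene keeps one diol for all centres and removes a whole ring: bromide 14 is one step from phenol 13.

**12 ⇒ 11 ⇒ 10.** Trifluoroborate 12 is the coupling-ready form of boronic ester 11 and releases diol 2 for recovery. In 11 the bond C4–C7' is cut: C7' is a CH2 inserted into the C4–B bond of 10 with retention, which creates no stereocentre.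

**10 ⇒ 8 (through chloride 9).** The key cut: C3–C4 and C4–C5. C4 is inserted into the C3–B bond of 8 as a CHCl unit, and C5 enters as a silylmethyl nucleophile that displaces chloride. Against an aldol, crotylation or conjugate-addition construction of C4, this cut sets C4 by the reagent instead of by C3. The forward step must show the same sense of induction as the two before it and must not disturb the C2 ether.

**8 ⇒ 6 (through chloride 7).** C2–C3 and C3–CH3 are cut in the same way, with methyl as the nucleophile. Precursor 6 has one stereocentre.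

**6 ⇒ 3 + 4 (through chloride 5).** Aryl–C2 and C2–O are cut: the aryl group migrates from boron to an inserted carbon and prop-2-en-1-olate (from 4) displaces the chloride. Aryl boronic ester 3 is achiral apart from its diol.

**3 ⇒ 1 + 2.** The two B–O bonds are cut: boronic acid 1 and (R,R)-diol 2 condense. The diol is the only source of chirality in the route.

## Roads not taken

Alternative 1: The cut is C4–C5 and C5–O1, with C5 drawn from syngas. Homoallylic alcohol A1 would be hydroformylated with Rh(acac)(CO)2 and a phosphinite ligand that binds reversibly to the C2 hydroxyl, placing the formyl group on C4; the aldehyde closes onto the C2 hydroxyl to give lactol A2. Silane reduction of the lactol and debenzylation would finish the synthesis. Its merits are atom economy, ring formation in the key step, and only about three steps from A1 to the target. Its weak points are specific to this substrate. The alkene of A1 is a β-alkylstyrene, whose aryl group electronically favours formylation at C7', against the direction of the ligand. C4 would be set by relay from C3 through the directed transition state, not by a reagent. A1 itself still needs C2, C3 and the (E)-alkene from a separate asymmetric sequence. The lactol reduction passes through an oxocarbenium ion under Lewis acid beside the ionisable C2–O bond. In step count this road is clearly better than the chosen one. The chosen plan offers in return no regiochemical question and a C4 centre that does not depend on C3.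

Alternative 2: The cut is C7'–aryl and C3–CH3, with C4 taken from the epichlorohydrin-derived cyclopropane lactone A3. The Grignard reagent of 14 with catalytic CuBr·SMe2 would open the cyclopropane at its CH2, and the released enolate would be methylated with MeI to give A4. The merits are a cheap chiral pool available in both enantiomers, two C–C bonds in one flask, and no chiral reagent. The weak points are that C3 is made quaternary with an ester that must later be removed, which erases the information just installed and returns C3 to enolate equilibration. The guaiacyl group must then be added to the lactone carbonyl and the resulting lactol reduced, so C2 is fixed by hydride delivery to an oxocarbenium ion under substrate control. Because the target is all-trans, thermodynamics works for this road, and it is a serious competitor of similar or shorter length with cheaper reagents. The chosen plan sets each centre directly, carries no sacrificial group, and does not leave C2 to an oxocarbenium reduction.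

Alternative 3: The cut is C2–C3 and the lactone C–O bond. Aldehyde A5 and the (Z)-2-(methoxycarbonyl)crotylboronate A6 would react through a chair allylboration, and the borate alkoxide would close on the ester to give the trans methylene lactone A7. The syringyl ring would then be attached to the exocyclic methylene by conjugate arylation, C4 set by protonation or equilibration next to the carbonyl, and the lactone reduced to the oxolane in two operations. The merits are two stereocentres and the ring in one step from a commercial aldehyde, an epimerisable C4 that can settle trans, and a length of roughly six steps. The weak points: A6 is a deactivated allylboronate and A5 an electron-rich, sluggish aldehyde, so acid catalysis or heat is needed. Under those conditions the p-alkoxybenzylic lactone C–O bond can ionise. Absolute control needs a chiral boronate or chiral acid on top of this slow reaction. The final lactone-to-ether reduction again uses a Lewis acid next to C2. This is the shortest road, about half the length of the chosen plan. Against that, the chosen plan offers one reaction type with a predictable sense at all three centres, one recoverable director, and free exchange of any substituent by changing a nucleophile.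

Key step: step 4

Remark on the chemistry: the (R,R)-diol is taken to deliver (αS)-chlorides (CIP order Cl > C > B), as C2-symmetric (R,R)-1,2-diol boronic esters generally do; all configurations below follow from this.
Remark on the chemistry: boronic acid 1 and benzyl(chloromethyl)dimethylsilane are taken to be catalogue compounds; the Grignard reagent of step 4 is prepared from the silane with Mg in THF before use.

## Route

Step 1
Reactants: 1 [4-(benzyloxy)-3-methoxyphenyl]boronic acid; 2 (1R,2R)-1,2-dicyclohexylethane-1,2-diol
Product: 3 (4R,5R)-2-[4-(benzyloxy)-3-methoxyphenyl]-4,5-dicyclohexyl-1,3,2-dioxaborolane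
Conditions: toluene, rt; azeotropic removal of water
Reagents that add atoms: none
Why: Boronic acid–diol condensation to the five-membered dioxaborolane, driven by removal of water. No stereocentre is formed; the diol becomes the director for steps 2 to 4.

Step 2
Reactants: 3 (4R,5R)-2-[4-(benzyloxy)-3-methoxyphenyl]-4,5-dicyclohexyl-1,3,2-dioxaborolane; 4 prop-2-en-1-ol
Product: 6 (4R,5R)-2-{(R)-[4-(benzyloxy)-3-methoxyphenyl](prop-2-en-1-yloxy)methyl}-4,5-dicyclohexyl-1,3,2-dioxaborolane, via benzylic chloride 5 (not isolated)
Conditions: CH2Cl2, n-BuLi, THF, −100 °C; 3; ZnCl2, −100 °C → rt; then NaOCH2CH=CH2 (from 4, NaH), THF/DMSO, 0 °C → rt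
Reagents that add atoms: dichloromethane, ClCCl (used as dichloromethyllithium, [Li]C(Cl)Cl)
Why: Matteson homologation followed by alkoxide displacement: LiCHCl2 adds to boron, ZnCl2 promotes 1,2-migration of the aryl group to the (S)-chloride 5 under control of the (R,R)-diol, and the alkoxide adds to boron and migrates with inversion to give (R)-C2. The allyl ether is chosen because it can later be removed without acid or a benzylic oxidant.

Step 3
Reactants: 6 (4R,5R)-2-{(R)-[4-(benzyloxy)-3-methoxyphenyl](prop-2-en-1-yloxy)methyl}-4,5-dicyclohexyl-1,3,2-dioxaborolane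
Product: 8 (4R,5R)-2-{(1R,2S)-1-[4-(benzyloxy)-3-methoxyphenyl]-1-(prop-2-en-1-yloxy)propan-2-yl}-4,5-dicyclohexyl-1,3,2-dioxaborolane, via chloro boronic ester 7 (not isolated)
Conditions: CH2Cl2, n-BuLi, THF, −100 °C; 6; ZnCl2, −100 °C → rt; then MeMgBr, THF, −78 °C → rt
Reagents that add atoms: dichloromethane, ClCCl (used as dichloromethyllithium, [Li]C(Cl)Cl); methylmagnesium bromide, C[Mg]Br
Why: Second Matteson homologation: C2 migrates from boron to the new carbon with retention, the diol selects the chloride that leaves (7), and MeMgBr delivers methyl with inversion, setting C3. α-Alkoxyalkyl groups are established migrating groups in this chemistry, and the resulting β-alkoxy boronic ester is of a known, isolable type.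

Step 4
Reactants: 8 (4R,5R)-2-{(1R,2S)-1-[4-(benzyloxy)-3-methoxyphenyl]-1-(prop-2-en-1-yloxy)propan-2-yl}-4,5-dicyclohexyl-1,3,2-dioxaborolane
Product: 10 (4R,5R)-2-{(2R,3R,4R)-1-[benzyl(dimethyl)silyl]-4-[4-(benzyloxy)-3-methoxyphenyl]-3-methyl-4-(prop-2-en-1-yloxy)butan-2-yl}-4,5-dicyclohexyl-1,3,2-dioxaborolane, via chloro boronic ester 9 (not isolated)
Conditions: CH2Cl2, n-BuLi, THF, −100 °C; 8; ZnCl2, −100 °C → rt; then BnMe2SiCH2MgCl, THF, 0 °C → rt
Reagents that add atoms: dichloromethane, ClCCl (used as dichloromethyllithium, [Li]C(Cl)Cl); [(benzyldimethylsilyl)methyl]magnesium chloride, C[Si](C)(Cc1ccccc1)C[Mg]Cl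
Why: Matteson homologation followed by Grignard displacement; the closest known reaction type is iterative chain extension of chiral diol boronic esters with LiCHCl2/ZnCl2 and organomagnesium reagents. LiCHCl2 adds to the boron of 8 to give a tetracoordinate boronate; ZnCl2 bridges a dioxaborolane oxygen and one chloride, and C3 migrates from boron to carbon with retention as that chloride leaves, forming C3–C4 and chloride 9. The C2-symmetric (R,R)-diol decides which of the two diastereotopic chlorides departs, so the chloro carbon of 9 is (S) by reagent control, independent of C2 and C3. BnMe2SiCH2MgCl then adds to boron and its CH2 group migrates anti to the remaining chloride, forming C4–C5 with inversion and giving (R)-C4. No ring is closed in this step. The selectivity needed is the same sense of induction as in steps 2 and 3, and one diol supplies it because the order of introduction (alkoxide at C2, methyl at C3, silylmethyl at C4, C7' still to be inserted) makes all three centres ask for the same face. The 1,2-shifts must also outrun chloride exchange at C4 and loss of the C2 allyloxy group; ZnCl2 ties up free chloride, and once C3 has migrated boron is no longer β to the C2 ether. The benzyldimethylsilyl group is carried because it resists the next three steps and is opened to oxidation only by fluoride.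

Step 5
Reactants: 10 (4R,5R)-2-{(2R,3R,4R)-1-[benzyl(dimethyl)silyl]-4-[4-(benzyloxy)-3-methoxyphenyl]-3-methyl-4-(prop-2-en-1-yloxy)butan-2-yl}-4,5-dicyclohexyl-1,3,2-dioxaborolane
Product: 11 (4R,5R)-2-{(2R,3R,4R)-2-{[benzyl(dimethyl)silyl]methyl}-4-[4-(benzyloxy)-3-methoxyphenyl]-3-methyl-4-(prop-2-en-1-yloxy)butyl}-4,5-dicyclohexyl-1,3,2-dioxaborolane
Conditions: BrCH2Cl, n-BuLi, THF, −78 °C → rt
Reagents that add atoms: bromochloromethane, ClCBr (used as chloromethyllithium, [Li]CCl)
Why: Matteson-type CH2 insertion with chloromethyllithium made in situ: the boronate forms at −78 °C and C4 migrates to the CH2 carbon with retention on warming, placing boron on C7'. In situ halogen–lithium exchange keeps free n-BuLi away from the allyl ether and the benzylsilane.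

Step 6
Reactants: 11 (4R,5R)-2-{(2R,3R,4R)-2-{[benzyl(dimethyl)silyl]methyl}-4-[4-(benzyloxy)-3-methoxyphenyl]-3-methyl-4-(prop-2-en-1-yloxy)butyl}-4,5-dicyclohexyl-1,3,2-dioxaborolane
Product: 12 potassium {(2R,3R,4R)-2-{[benzyl(dimethyl)silyl]methyl}-4-[4-(benzyloxy)-3-methoxyphenyl]-3-methyl-4-(prop-2-en-1-yloxy)butyl}trifluoroborate
Conditions: KHF2, MeOH/H2O, rt
Reagents that add atoms: potassium hydrogen difluoride, [K+].[F-].F
Why: Boronic ester to trifluoroborate exchange with KHF2, which releases diol 2 for recovery. The primary alkyltrifluoroborate is the form best suited to sp3–sp2 Suzuki–Miyaura coupling; no stereocentre is touched.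

Step 7
Reactants: 13 4-bromo-2,6-dimethoxyphenol
Product: 14 2-(benzyloxy)-5-bromo-1,3-dimethoxybenzene
Conditions: BnBr, K2CO3, DMF, rt
Reagents that add atoms: benzyl bromide, BrCc1ccccc1
Why: Williamson ether synthesis on the phenol. The benzyl ether survives the coupling and leaves together with the other one in step 12.

Step 8
Reactants: 12 potassium {(2R,3R,4R)-2-{[benzyl(dimethyl)silyl]methyl}-4-[4-(benzyloxy)-3-methoxyphenyl]-3-methyl-4-(prop-2-en-1-yloxy)butyl}trifluoroborate; 14 2-(benzyloxy)-5-bromo-1,3-dimethoxybenzene
Product: 15 benzyl{(2R,3R,4R)-2-[4-(benzyloxy)-3,5-dimethoxybenzyl]-4-[4-(benzyloxy)-3-methoxyphenyl]-3-methyl-4-(prop-2-en-1-yloxy)butyl}dimethylsilane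
Conditions: Pd(OAc)2 (5 mol%), RuPhos (10 mol%), K2CO3, toluene/H2O (10:1), 85 °C
Reagents that add atoms: none
Why: Suzuki–Miyaura coupling of a primary alkyltrifluoroborate with an aryl bromide, forming C7'–aryl; slow hydrolysis of the trifluoroborate feeds transmetalation and the bulky dialkylbiarylphosphine favours reductive elimination over β-hydride elimination. An alkyl allyl ether and a benzylsilane are not activated by zerovalent palladium under aqueous carbonate.

Step 9
Reactants: 15 benzyl{(2R,3R,4R)-2-[4-(benzyloxy)-3,5-dimethoxybenzyl]-4-[4-(benzyloxy)-3-methoxyphenyl]-3-methyl-4-(prop-2-en-1-yloxy)butyl}dimethylsilane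
Product: 17 (2R,3R,4R)-2-[4-(benzyloxy)-3,5-dimethoxybenzyl]-4-[4-(benzyloxy)-3-methoxyphenyl]-3-methyl-4-(prop-2-en-1-yloxy)butan-1-ol, via fluorosilane 16 (not isolated)
Conditions: Bu4NF, THF, 0 °C → rt; then KHCO3, 30% H2O2, MeOH/THF, 40 °C
Reagents that add atoms: hydrogen peroxide, OO
Why: Tamao–Fleming oxidation of a benzyldimethylsilyl group: fluoride cleaves the benzyl–silicon bond to give fluorosilane 16, which basic H2O2 oxidises to the C5 alcohol. The conditions are non-acidic and should leave the allyl ether, the benzyl ethers and the electron-rich rings alone.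

Step 10
Reactants: 17 (2R,3R,4R)-2-[4-(benzyloxy)-3,5-dimethoxybenzyl]-4-[4-(benzyloxy)-3-methoxyphenyl]-3-methyl-4-(prop-2-en-1-yloxy)butan-1-ol
Product: 18 (1R,2R,3R)-3-[4-(benzyloxy)-3,5-dimethoxybenzyl]-1-[4-(benzyloxy)-3-methoxyphenyl]-2-methylbutane-1,4-diol
Conditions: [CpRu(MeCN)3]PF6 (2 mol%), quinoline-2-carboxylic acid (2 mol%), MeOH, 30 °C
Reagents that add atoms: none
Why: Ruthenium-catalysed deallylation of an alkyl allyl ether through a π-allyl ruthenium intermediate, the allyl group passing to methanol. The medium is neutral, so the C2–O bond is not ionised and C2 keeps its configuration.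

Step 11
Reactants: 18 (1R,2R,3R)-3-[4-(benzyloxy)-3,5-dimethoxybenzyl]-1-[4-(benzyloxy)-3-methoxyphenyl]-2-methylbutane-1,4-diol
Product: 20 (2R,3R,4R)-4-[4-(benzyloxy)-3,5-dimethoxybenzyl]-2-[4-(benzyloxy)-3-methoxyphenyl]-3-methyloxolane, via primary tosylate 19 (not isolated)
Conditions: NaH, THF, 0 °C; then 1-(4-methylbenzenesulfonyl)imidazole, 0 °C → rt
Reagents that add atoms: none
Why: One-flask cycloetherification of a 1,4-diol: the less hindered primary alkoxide is sulfonylated and the C2 alkoxide displaces the tosylate in a 5-exo-tet Williamson closure of O1–C5. No bond to a stereocentre is broken, so the (2R,3R,4R) pattern passes into the ring.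

Step 12
Reactants: 20 (2R,3R,4R)-4-[4-(benzyloxy)-3,5-dimethoxybenzyl]-2-[4-(benzyloxy)-3-methoxyphenyl]-3-methyloxolane
Product: 21 (2R,3R,4R)-2-(4-hydroxy-3-methoxyphenyl)-4-(4-hydroxy-3,5-dimethoxybenzyl)-3-methyloxolane
Conditions: H2 (1 atm), Pd/C (10% Pd on carbon), EtOAc, rt
Reagents that add atoms: none
Why: Hydrogenolysis of the two aryl benzyl ethers under neutral conditions. Aryl benzyl ethers should cleave faster than the cyclic benzylic C2–O1 bond, and the reaction is stopped after uptake of two equivalents of hydrogen.

## Compound list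

1 | [4-(benzyloxy)-3-methoxyphenyl]boronic acid | COc1cc(B(O)O)ccc1OCc1ccccc1 | starting material
2 | (1R,2R)-1,2-dicyclohexylethane-1,2-diol | O[C@H](C1CCCCC1)[C@H](O)C1CCCCC1 | starting material
3 | (4R,5R)-2-[4-(benzyloxy)-3-methoxyphenyl]-4,5-dicyclohexyl-1,3,2-dioxaborolane | COc1cc(B2O[C@H](C3CCCCC3)[C@@H](C4CCCCC4)O2)ccc1OCc1ccccc1 | intermediate
4 | prop-2-en-1-ol | C=CCO | starting material
5 | (4R,5R)-2-{(S)-[4-(benzyloxy)-3-methoxyphenyl](chloro)methyl}-4,5-dicyclohexyl-1,3,2-dioxaborolane | COc1cc([C@@H](Cl)B2O[C@H](C3CCCCC3)[C@@H](C4CCCCC4)O2)ccc1OCc1ccccc1 | intermediate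
6 | (4R,5R)-2-{(R)-[4-(benzyloxy)-3-methoxyphenyl](prop-2-en-1-yloxy)methyl}-4,5-dicyclohexyl-1,3,2-dioxaborolane | COc1cc([C@H](OCC=C)B2O[C@H](C3CCCCC3)[C@@H](C4CCCCC4)O2)ccc1OCc1ccccc1 | intermediate
7 | (4R,5R)-2-{(1S,2S)-2-[4-(benzyloxy)-3-methoxyphenyl]-1-chloro-2-(prop-2-en-1-yloxy)ethyl}-4,5-dicyclohexyl-1,3,2-dioxaborolane | COc1cc([C@H](OCC=C)[C@@H](Cl)B2O[C@H](C3CCCCC3)[C@@H](C4CCCCC4)O2)ccc1OCc1ccccc1 | intermediate
8 | (4R,5R)-2-{(1R,2S)-1-[4-(benzyloxy)-3-methoxyphenyl]-1-(prop-2-en-1-yloxy)propan-2-yl}-4,5-dicyclohexyl-1,3,2-dioxaborolane | COc1cc([C@H](OCC=C)[C@H](C)B2O[C@H](C3CCCCC3)[C@@H](C4CCCCC4)O2)ccc1OCc1ccccc1 | intermediate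
9 | (4R,5R)-2-{(1S,2S,3R)-3-[4-(benzyloxy)-3-methoxyphenyl]-1-chloro-2-methyl-3-(prop-2-en-1-yloxy)propyl}-4,5-dicyclohexyl-1,3,2-dioxaborolane | COc1cc([C@H](OCC=C)[C@H](C)[C@@H](Cl)B2O[C@H](C3CCCCC3)[C@@H](C4CCCCC4)O2)ccc1OCc1ccccc1 | intermediate
10 | (4R,5R)-2-{(2R,3R,4R)-1-[benzyl(dimethyl)silyl]-4-[4-(benzyloxy)-3-methoxyphenyl]-3-methyl-4-(prop-2-en-1-yloxy)butan-2-yl}-4,5-dicyclohexyl-1,3,2-dioxaborolane | COc1cc([C@H](OCC=C)[C@H](C)[C@H](C[Si](C)(C)Cc2ccccc2)B2O[C@H](C3CCCCC3)[C@@H](C4CCCCC4)O2)ccc1OCc1ccccc1 | intermediate
11 | (4R,5R)-2-{(2R,3R,4R)-2-{[benzyl(dimethyl)silyl]methyl}-4-[4-(benzyloxy)-3-methoxyphenyl]-3-methyl-4-(prop-2-en-1-yloxy)butyl}-4,5-dicyclohexyl-1,3,2-dioxaborolane | COc1cc([C@H](OCC=C)[C@H](C)[C@H](C[Si](C)(C)Cc2ccccc2)CB2O[C@H](C3CCCCC3)[C@@H](C4CCCCC4)O2)ccc1OCc1ccccc1 | intermediate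
12 | potassium {(2R,3R,4R)-2-{[benzyl(dimethyl)silyl]methyl}-4-[4-(benzyloxy)-3-methoxyphenyl]-3-methyl-4-(prop-2-en-1-yloxy)butyl}trifluoroborate | [K+].COc1cc([C@H](OCC=C)[C@H](C)[C@H](C[Si](C)(C)Cc2ccccc2)C[B-](F)(F)F)ccc1OCc1ccccc1 | intermediate
13 | 4-bromo-2,6-dimethoxyphenol | COc1cc(Br)cc(OC)c1O | starting material
14 | 2-(benzyloxy)-5-bromo-1,3-dimethoxybenzene | COc1cc(Br)cc(OC)c1OCc1ccccc1 | intermediate
15 | benzyl{(2R,3R,4R)-2-[4-(benzyloxy)-3,5-dimethoxybenzyl]-4-[4-(benzyloxy)-3-methoxyphenyl]-3-methyl-4-(prop-2-en-1-yloxy)butyl}dimethylsilane | COc1cc([C@H](OCC=C)[C@H](C)[C@H](C[Si](C)(C)Cc2ccccc2)Cc2cc(OC)c(OCc3ccccc3)c(OC)c2)ccc1OCc1ccccc1 | intermediate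
16 | {(2R,3R,4R)-2-[4-(benzyloxy)-3,5-dimethoxybenzyl]-4-[4-(benzyloxy)-3-methoxyphenyl]-3-methyl-4-(prop-2-en-1-yloxy)butyl}fluorodimethylsilane | COc1cc([C@H](OCC=C)[C@H](C)[C@H](C[Si](C)(C)F)Cc2cc(OC)c(OCc3ccccc3)c(OC)c2)ccc1OCc1ccccc1 | intermediate
17 | (2R,3R,4R)-2-[4-(benzyloxy)-3,5-dimethoxybenzyl]-4-[4-(benzyloxy)-3-methoxyphenyl]-3-methyl-4-(prop-2-en-1-yloxy)butan-1-ol | COc1cc([C@H](OCC=C)[C@H](C)[C@H](CO)Cc2cc(OC)c(OCc3ccccc3)c(OC)c2)ccc1OCc1ccccc1 | intermediate
18 | (1R,2R,3R)-3-[4-(benzyloxy)-3,5-dimethoxybenzyl]-1-[4-(benzyloxy)-3-methoxyphenyl]-2-methylbutane-1,4-diol | COc1cc([C@H](O)[C@H](C)[C@H](CO)Cc2cc(OC)c(OCc3ccccc3)c(OC)c2)ccc1OCc1ccccc1 | intermediate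
19 | (2R,3R,4R)-2-[4-(benzyloxy)-3,5-dimethoxybenzyl]-4-[4-(benzyloxy)-3-methoxyphenyl]-4-hydroxy-3-methylbutyl 4-methylbenzenesulfonate (present in the flask as its sodium alkoxide) | COc1cc([C@H](O)[C@H](C)[C@H](COS(=O)(=O)c2ccc(C)cc2)Cc2cc(OC)c(OCc3ccccc3)c(OC)c2)ccc1OCc1ccccc1 | intermediate
20 | (2R,3R,4R)-4-[4-(benzyloxy)-3,5-dimethoxybenzyl]-2-[4-(benzyloxy)-3-methoxyphenyl]-3-methyloxolane | COc1cc([C@@H]2OC[C@H](Cc3cc(OC)c(OCc4ccccc4)c(OC)c3)[C@H]2C)ccc1OCc1ccccc1 | intermediate
21 | (2R,3R,4R)-2-(4-hydroxy-3-methoxyphenyl)-4-(4-hydroxy-3,5-dimethoxybenzyl)-3-methyloxolane | COc1cc([C@@H]2OC[C@H](Cc3cc(OC)c(O)c(OC)c3)[C@H]2C)ccc1O | target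

## Step count and least certain steps

Total: 12 steps. Longest linear sequence: 11 steps (steps 1–6 and 8–12, from 1 to 21); step 7 is a one-step side branch.

**Step 4 (key step).** The likeliest failure is slow transfer of the hindered, carbanion-stabilised silylmethyl group from the mixed boronate, which would leave time for chloride exchange at C4 (epimerisation) and for migration of a diol oxygen in place of carbon. A second possibility is zinc-assisted loss of the C2 allyloxy group from the boronate of 8 before C3 has migrated, because C2 is an electron-rich benzylic ether carbon β to boron.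

**Step 2.** The likeliest failure is loss of configurational purity at C2: chloride exchange or ionisation of the p-alkoxybenzylic chloride 5, helped by ZnCl2, could occur before the alkoxide arrives. Fallback: it sets out from 18 and returns at 20. Because the diol still fixes C3 and C4 in steps 3 and 4, partly scrambled material would reach the diol stage as 18 accompanied by its C2 epimer (1S,2R,3R)-3-[4-(benzyloxy)-3,5-dimethoxybenzyl]-1-[4-(benzyloxy)-3-methoxyphenyl]-2-methylbutane-1,4-diol F1. The mixture of 18 and F1 is then cyclised, in place of step 11, with catalytic 10-camphorsulfonic acid in CH2Cl2 at 0 °C: the benzylic hydroxyl ionises to a p-alkoxybenzyl cation and the C5 hydroxyl should add trans to the C3 methyl group. The ring bond formed is then O1–C2 and C2 is set at the end by C3, so 18 and F1 should converge on 20. Low temperature and short exposure to the acid are needed so that Friedel–Crafts closure of the cation onto the syringyl ring does not compete.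

**Step 8 (with step 6).** The likeliest failure is slow transmetalation of the β-branched alkylboron species, with protodeboronation or β-hydride elimination taking over; incomplete release of boron from the robust diol ester in step 6 is a related risk. Fallback: it sets out from 11 and returns at 15, bypassing 12. Oxidation of 11 with NaBO3·4H2O in THF/H2O (the benzylsilane is inert to peroxide without fluoride) should give (2S,3R,4R)-2-{[benzyl(dimethyl)silyl]methyl}-4-[4-(benzyloxy)-3-methoxyphenyl]-3-methyl-4-(prop-2-en-1-yloxy)butan-1-ol F2. Treatment of F2 with I2, PPh3 and imidazole should give benzyl{(2R,3R,4R)-4-[4-(benzyloxy)-3-methoxyphenyl]-2-(iodomethyl)-3-methyl-4-(prop-2-en-1-yloxy)butyl}dimethylsilane F3. Zinc dust with LiCl in THF should insert into the C–I bond of F3 to give {(2R,3R,4R)-2-{[benzyl(dimethyl)silyl]methyl}-4-[4-(benzyloxy)-3-methoxyphenyl]-3-methyl-4-(prop-2-en-1-yloxy)butyl}(iodo)zinc F4, and Negishi coupling of F4 with 14 (Pd(OAc)2, SPhos, THF) should give 15.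

**Step 12.** The likeliest failure is hydrogenolytic opening of the benzylic C2–O1 bond once the guaiacyl phenol is free, by over-reduction at the metal surface. Fallback: it sets out from 20 and returns at 21. The benzyl ethers are cleaved by Lewis-acid debenzylation with BCl3 and pentamethylbenzene as cation scavenger in CH2Cl2 at −78 °C, with a cold quench so that the Lewis acid has little time to act on the C2–O1 bond. No hydrogen or metal surface is involved, and no new compound is made on the way.

## Further compounds

F1 | step 2 | (1S,2R,3R)-3-[4-(benzyloxy)-3,5-dimethoxybenzyl]-1-[4-(benzyloxy)-3-methoxyphenyl]-2-methylbutane-1,4-diol | COc1cc([C@@H](O)[C@H](C)[C@H](CO)Cc2cc(OC)c(OCc3ccccc3)c(OC)c2)ccc1OCc1ccccc1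
F2 | step 8 | (2S,3R,4R)-2-{[benzyl(dimethyl)silyl]methyl}-4-[4-(benzyloxy)-3-methoxyphenyl]-3-methyl-4-(prop-2-en-1-yloxy)butan-1-ol | COc1cc([C@H](OCC=C)[C@H](C)[C@H](C[Si](C)(C)Cc2ccccc2)CO)ccc1OCc1ccccc1
F3 | step 8 | benzyl{(2R,3R,4R)-4-[4-(benzyloxy)-3-methoxyphenyl]-2-(iodomethyl)-3-methyl-4-(prop-2-en-1-yloxy)butyl}dimethylsilane | COc1cc([C@H](OCC=C)[C@H](C)[C@H](C[Si](C)(C)Cc2ccccc2)CI)ccc1OCc1ccccc1
F4 | step 8 | {(2R,3R,4R)-2-{[benzyl(dimethyl)silyl]methyl}-4-[4-(benzyloxy)-3-methoxyphenyl]-3-methyl-4-(prop-2-en-1-yloxy)butyl}(iodo)zinc | COc1cc([C@H](OCC=C)[C@H](C)[C@H](C[Si](C)(C)Cc2ccccc2)C[Zn]I)ccc1OCc1ccccc1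
F0 | step 12 | none | none
A1 | alternative 1 | (1R,2R,3E)-4-[4-(benzyloxy)-3,5-dimethoxyphenyl]-1-[4-(benzyloxy)-3-methoxyphenyl]-2-methylbut-3-en-1-ol | COc1cc([C@H](O)[C@H](C)/C=C/c2cc(OC)c(OCc3ccccc3)c(OC)c2)ccc1OCc1ccccc1
A2 | alternative 1 | (3R,4R,5R)-3-[4-(benzyloxy)-3,5-dimethoxybenzyl]-5-[4-(benzyloxy)-3-methoxyphenyl]-4-methyloxolan-2-ol (either anomer) | COc1cc([C@@H]2OC(O)[C@H](Cc3cc(OC)c(OCc4ccccc4)c(OC)c3)[C@H]2C)ccc1OCc1ccccc1
A3 | alternative 2 | ethyl (1S,5R)-2-oxo-3-oxabicyclo[3.1.0]hexane-1-carboxylate | O=C1OC[C@@H]2C[C@]12C(=O)OCC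
A4 | alternative 2 | ethyl (3R,4R)-4-[4-(benzyloxy)-3,5-dimethoxybenzyl]-3-methyl-2-oxooxolane-3-carboxylate (methyl trans to the arylmethyl group) | O=C2OC[C@H](Cc3cc(OC)c(OCc4ccccc4)c(OC)c3)[C@]2(C)C(=O)OCC
A5 | alternative 3 | 4-(benzyloxy)-3-methoxybenzaldehyde | COc1cc(C=O)ccc1OCc1ccccc1
A6 | alternative 3 | methyl (2Z)-2-[(4,4,5,5-tetramethyl-1,3,2-dioxaborolan-2-yl)methyl]but-2-enoate | C/C=C(/CB1OC(C)(C)C(C)(C)O1)C(=O)OC
A7 | alternative 3 | (4R,5R)-5-[4-(benzyloxy)-3-methoxyphenyl]-4-methyl-3-methylideneoxolan-2-one | COc1cc([C@@H]2OC(=O)C(=C)[C@H]2C)ccc1OCc1ccccc1
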